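## Structural features

Asterelin A has no stereogenic centre; it is a macrocyclic bis(bibenzyl) in which a dibenzofuran is part of an 18-membered ring. The tricycle consists of an oxygenated benzo ring (C1, C2, C3, C4, C4a, C9b), the furan (C4a, O5, C5a, C9a, C9b) and a second benzo ring (C5a to C9a). From C1 an ethano bridge runs to a para-phenylene ring. The para oxygen of that ring is bonded to C3' of a 1,3,4-trisubstituted catechol-type ring, which a second ethano bridge ties back to C7. The fragile groups are the two free phenols (C3–OH, and C4'–OH ortho to the diaryl ether oxygen), which make the arenes oxidation-prone, and the four benzylic CH2 groups. The three oxygens must also be told apart, since only the phenylene oxygen closes the macrocycle. The real difficulty is twofold: the crowded benzo ring, where the C1 bridge, the C9b aryl bond and the C4a oxygen are contiguous and the C3 hydroxyl sits meta to the bridge, and the closure of a macrocycle around a rigid planar tricycle. The key step uses the fact that C1, C2, C3, C4, C4a and C9b can be drawn from three alkynes: C9b/C1 from an arylalkyne carrying the bridge, C4a/C4 from an aryl ethynyl ether, and C2/C3 from a borylacetylene. Furan and benzene ring then form together and the C1/C3 meta pattern is fixed by construction.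

## Logic of the disconnections

**24 ⇒ 23.** The two O–CH3 bonds at C3 and C4' are cut. Both phenols must stay masked while the third oxygen forms the diaryl ether, and one common mask allows a single final operation. The demand is a demethylation that leaves the diaryl ether and the furan C–O bonds (all on sp2 carbon) intact.

**23 ⇒ 22.** The C–O bond between the phenylene oxygen and C3' is cut. It is the only ring bond of the macrocycle that is a heteroatom bond outside the tricycle, and cutting it gives an open chain with both bridges in place. The forward step must be an intramolecular copper-mediated etherification at high dilution on a hindered, electron-rich bromide, with exactly one free phenol present.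

**22 ⇒ 21.** The O–benzyl bond is cut. The benzyl group carried the phenylene oxygen through all the organometallic steps. Its removal must spare the C–Br bond and the two methyl ethers, which rules out hydrogenolysis.

**21 ⇒ 18 + 19 (through 20).** The CH2–aryl bond between the C7 bridge and the catechol ring is cut. The bromo-methoxy ring then enters as a simple dihaloarene and the two bridge carbons come from a vinyl group. The forward step needs terminal hydroboration and palladium insertion into C–I but not into C–Br.

**18 ⇒ 16 + 17.** The C7–vinyl bond is cut back to the C7 chloride. Chlorine is the one halogen that can ride through the organolithium step, so it is the handle. The coupling therefore needs a catalyst that activates an aryl chloride.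

**16 ⇒ 15 ⇒ 14.** The O–CH3 bond is cut and then C3–O is traced back to C3–B. Boron is the masked hydroxyl that the ring construction delivers. The forward steps are a mild C–B oxidation and an O-methylation.

**14 ⇒ 12 + 13.** The bonds C9b–C4a, C4–C3 and C2–C1 are cut, which removes the furan and the oxygenated benzo ring in one stroke. What remains is a monocyclic diyne and a two-carbon alkyne. The forward step must favour cross- over self-trimerization and must place boron next to the unsubstituted terminus.

**12 ⇒ 9 (through 10 and 11).** The ethynyl ether is traced back to a 1,2-dichlorovinyl ether (two C–Cl bonds). This is a stable, storable precursor of the sensitive ynol ether. The demand is an elimination/exchange with an alkyllithium that leaves the aryl chloride alone.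

**9 ⇒ 8 + 4.** The aryl–C(sp) bond is cut. This separates the halophenol part from the arylbutyne that carries the future C1 bridge. The coupling must discriminate C–I from vinylic and aryl C–Cl.

**8 ⇒ 5 + 6 (through 7).** The O–C(vinyl) bond is cut. Etherification before the alkynylation keeps an ortho-alkynylphenol from ever forming and closing to a benzofuran.

**4 ⇒ 1 + 2 (through 3).** The benzylic CH2–CH2 bond is cut, giving a benzylic electrophile and a three-carbon propargyl nucleophile whose acetylenic end is blocked by silicon.

## Other disconnections considered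

**Alternative 1:** The cut is the O5–C5a bond of the furan, made last. The precursor A1 is the 18-membered macrocycle in which C9b–C9a already exists as a biaryl bond, C4a carries a free hydroxyl and C3 and C4' carry methoxy groups. In the forward step, catalytic Pd(OAc)2 with an N-heterocyclic carbene and a hindered sodium arenecarboxylate under air would palladate the C–H ortho to the biaryl bond from the bound phenoxide. C–O reductive elimination from divalent palladium would then give A2, which is the same compound as 23, and air would reoxidize zerovalent palladium.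

- In favour: the two ortho C–H bonds of the para-linked ring are equivalent, so there is no regiochemical question. The furan oxygen is already in place, and only the demethylation follows.
- Against: A1 needs its own macrocyclization, a biaryl flanked by two ortho substituents, and a resorcinol whose two oxygens are differentiated. The six-membered palladacycle requires the two rings to become coplanar inside the macrocycle, so strain builds at the transition state. Hot aerobic palladium chemistry meets four benzylic CH2 groups and an electron-rich phenol on the most valuable intermediate.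
- Comparison: on structure the chosen plan fixes the tricycle early at room temperature and leaves only a flexible ether closure for the end. On mechanism, alternative 1 relies on a slow C–O reductive elimination, whereas the chosen plan relies on a facile metallacycle pathway. On step economy after the key step, alternative 1 is the better plan (one step against seven), and it is at least equal in having no orientation problem. Over the whole route it is expected to be no shorter, because A1 is itself a long target.

**Alternative 2:** The cut runs through C9b–C1 and C4–C4a. The arylacetate A3 and the enone A4 would be combined with t-BuOK: conjugate addition of the ester enolate, then Claisen closure of the methyl ketone enolate onto the ester, giving the dione A5. A5 would be trans by equilibration (both substituents equatorial) and racemic, and both centres are erased later. Dehydrogenation to the resorcinol and displacement of fluoride by the C4a oxygen would lead to A6, the bromo analogue of 15.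

- In favour: cheap reagents and no noble metal or sensitive ynol ether. The positions of both oxygens follow from connectivity alone, and the bromide is a more reactive handle than chloride.
- Against: the enone is enolizable at its γ-position, so proton transfer and oligomerization compete with the conjugate addition. The ring arrives four hydrogens short of aromatic, and oxidizing a 1,3-dione to a resorcinol while keeping C–Br and O–benzyl is delicate. The fluoride is not activated, so the furan closure needs forcing heat.
- Comparison: on structure both plans build the same ring, but the chosen plan delivers it at the arene oxidation level. On mechanism this is polar enolate chemistry against metallacycle chemistry. On step economy the two are about equal up to the 3-hydroxydibenzofuran, and alternative 2 is better on cost and scale. The chosen plan is better on mildness and on predictability of the aromatic substitution pattern.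

**Alternative 3:** The cuts are C1–CH2 and the biaryl bond C9b–C9a. The aryl iodide A7, the phenethyl bromide A8 and the boronic acid A9 would be joined by palladium/norbornene catalysis (Pd(OAc)2, triarylphosphine, Cs2CO3). This is ortho C–H alkylation through an aryl–norbornyl palladacycle and a tetravalent palladium intermediate, followed by norbornene extrusion and ipso Suzuki termination, giving A10. Removal of both benzyl groups and displacement of fluoride by the C4a phenol would give A11.

- In favour: it is the most convergent plan, with three simple pieces joined in one operation. The C3 oxygen is present from the start, so no C–B oxidation is needed. A7 has exactly one free ortho position, so over-alkylation is excluded.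
- Against: A8 is prone to base-induced elimination to the styrene and to β-hydride loss. The termination must forge a biaryl with three ortho substituents using an ortho-fluoro boronic acid that protodeboronates easily under carbonate. The two benzyl ethers are not differentiated, so A11 carries a free phenylene hydroxyl that must be re-masked before the C7 chemistry. The furan closure again uses an unactivated fluoride.
- Comparison: on structure it reaches the same chloro-dibenzofuran stage as 16. On mechanism it stacks several competing palladium pathways in one flask, where the chosen plan has a single well-defined catalytic event. On step economy alternative 3 is clearly better (about three steps to the tricycle against seven). The chosen plan is preferred only because its ring-forming step carries less risk.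

Key step: step 5

Remark on the chemistry: the phenol is used as its 2-iodo analogue 5 rather than the 2-bromo compound, so that the alkynylation runs at room temperature beside vinylic and aryl C–Cl bonds. Chlorine is kept at the future C7 because it tolerates n-BuLi. The atom mapping of diyne and monoalkyne onto C1 to C4, C4a and C9b was checked against the target and needed no correction. Dibenzofuran numbering (C1 to C9b, O5) is used throughout.

## Route

Step 1
Reactants: 1 4-(benzyloxy)benzyl chloride; 2 trimethyl(prop-1-yn-1-yl)silane
Product: 4 1-(benzyloxy)-4-(but-3-yn-1-yl)benzene, via silylated butyne 3 (not isolated)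
Conditions: 2, n-BuLi, THF, −78 °C; then 1, −78 °C → rt; then MeOH, K2CO3, rt
Reagents that add atoms: none
Why: Propargylic lithiation of 2 and SN2 alkylation by the activated benzylic chloride give the silylalkyne 3, the silyl group blocking the acetylenic end and disfavouring allene formation; methanolic carbonate then cleaves the C(sp)–Si bond (propargyl anion alkylation, protodesilylation).

Step 2
Reactants: 5 5-chloro-2-iodophenol; 6 trichloroethylene
Product: 8 4-chloro-2-{[(E)-1,2-dichloroethenyl]oxy}-1-iodobenzene, via dichloroacetylene 7 (not isolated)
Conditions: K2CO3, DMF, 70 °C, under N2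
Reagents that add atoms: none
Why: Carbonate dehydrochlorinates 6 to dichloroacetylene, to which the phenoxide adds anti to give the E dichlorovinyl ether (the standard dichlorovinyl ether synthesis); the aryl C–I and C–Cl bonds are inert to these conditions.

Step 3
Reactants: 8 4-chloro-2-{[(E)-1,2-dichloroethenyl]oxy}-1-iodobenzene; 4 1-(benzyloxy)-4-(but-3-yn-1-yl)benzene
Product: 9 1-{4-[4-(benzyloxy)phenyl]but-1-yn-1-yl}-4-chloro-2-{[(E)-1,2-dichloroethenyl]oxy}benzene
Conditions: PdCl2(PPh3)2 (cat.), CuI (cat.), Et3N, THF, rt
Reagents that add atoms: none
Why: Sonogashira coupling; zerovalent palladium inserts into C–I at room temperature far faster than into the vinylic or aryl C–Cl bonds, and the masked phenol cannot cyclize onto the new alkyne.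

Step 4
Reactants: 9 1-{4-[4-(benzyloxy)phenyl]but-1-yn-1-yl}-4-chloro-2-{[(E)-1,2-dichloroethenyl]oxy}benzene
Product: 12 1-{4-[4-(benzyloxy)phenyl]but-1-yn-1-yl}-4-chloro-2-(ethynyloxy)benzene, via chloroethynyl ether 10 (not isolated), via lithium acetylide 11 (not isolated)
Conditions: n-BuLi (2.3 equiv), Et2O, −78 → −40 °C; then H2O, −78 → 0 °C
Reagents that add atoms: none
Why: Deprotonation of the vinylic hydrogen and elimination of chloride give the chloroalkyne, chlorine–lithium exchange gives the lithium acetylide, and water protonates it (the known dichlorovinyl ether to ynol ether conversion); at −78 °C the aryl chloride, the internal alkyne and the benzyl ether are not attacked.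

Step 5
Reactants: 12 1-{4-[4-(benzyloxy)phenyl]but-1-yn-1-yl}-4-chloro-2-(ethynyloxy)benzene; 13 2-ethynyl-4,4,5,5-tetramethyl-1,3,2-dioxaborolane
Product: 14 2-(1-{2-[4-(benzyloxy)phenyl]ethyl}-7-chlorodibenzo[b,d]furan-3-yl)-4,4,5,5-tetramethyl-1,3,2-dioxaborolane
Conditions: [Rh(cod)2]BF4 (5 mol%), rac-BINAP (5 mol%), H2 pre-activation, 13 (3 equiv), CH2Cl2, rt, slow addition of 12
Reagents that add atoms: none
Why: Hydrogenation of the cod ligands leaves a cationic monovalent rhodium–BINAP fragment that binds both alkynes of 12 and couples them oxidatively to a rhodacyclopentadiene of trivalent rhodium, forming C9b–C4a. This bond closes the furan as a five-membered ring through the C9a–C5a–O5 tether (metal-templated oxidative cyclization of a 1,6-diyne). Coordination and insertion of 13 into a Rh–C bond, then C–C reductive elimination, form C4–C3 and C2–C1 and close the benzene ring as the six-membered ring of a formal (2+2+2) cycloaddition. The closest known reaction type is the cationic rhodium-catalysed cycloaddition of phenol-tethered aryl ethynyl ether diynes with terminal monoalkynes to dibenzofurans, and alkynylboronates are established monoalkyne partners in cyclotrimerizations. No stereocentre is formed, so the racemic ligand suffices. Two selectivities are needed: cross- over self-trimerization, secured by slow addition of 12 to an excess of 13, and the orientation of 13, secured by the substrate because the metallacycle carbon from the ynol terminus carries only hydrogen while the other carries the arylethyl chain, so the bulky dioxaborolane should end at C3 next to C4–H and meta to the C1 chain. Aryl chloride, benzyl ether and the product C–B bond are inert to the catalyst at room temperature.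

Step 6
Reactants: 14 2-(1-{2-[4-(benzyloxy)phenyl]ethyl}-7-chlorodibenzo[b,d]furan-3-yl)-4,4,5,5-tetramethyl-1,3,2-dioxaborolane
Product: 15 1-{2-[4-(benzyloxy)phenyl]ethyl}-7-chlorodibenzo[b,d]furan-3-ol
Conditions: 30% H2O2, aq. NaOH, THF, 0 °C → rt
Reagents that add atoms: hydrogen peroxide, OO
Why: Hydroperoxide adds to boron, the aryl group migrates from boron to oxygen and the borate is hydrolysed (standard arylboronate oxidation), giving the C3 phenol; nothing else in 14 reacts with cold alkaline peroxide.

Step 7
Reactants: 15 1-{2-[4-(benzyloxy)phenyl]ethyl}-7-chlorodibenzo[b,d]furan-3-ol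
Product: 16 1-{2-[4-(benzyloxy)phenyl]ethyl}-7-chloro-3-methoxydibenzo[b,d]furan
Conditions: MeI, K2CO3, acetone, reflux
Reagents that add atoms: iodomethane, CI
Why: Williamson O-methylation of the only free phenol; the methyl ether masks C3–OH through the palladium and copper steps and leaves together with the catechol methyl ether at the end.

Step 8
Reactants: 16 1-{2-[4-(benzyloxy)phenyl]ethyl}-7-chloro-3-methoxydibenzo[b,d]furan; 17 2-ethenyl-4,4,5,5-tetramethyl-1,3,2-dioxaborolane
Product: 18 1-{2-[4-(benzyloxy)phenyl]ethyl}-7-ethenyl-3-methoxydibenzo[b,d]furan
Conditions: Pd(OAc)2 (cat.), SPhos, K3PO4, 1,4-dioxane/H2O, 90 °C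
Reagents that add atoms: none
Why: Suzuki–Miyaura vinylation of an aryl chloride, for which the electron-rich dialkylbiarylphosphine makes oxidative addition feasible; 16 has no other carbon–halogen bond.

Step 9
Reactants: 18 1-{2-[4-(benzyloxy)phenyl]ethyl}-7-ethenyl-3-methoxydibenzo[b,d]furan; 19 2-bromo-4-iodo-1-methoxybenzene
Product: 21 1-{2-[4-(benzyloxy)phenyl]ethyl}-7-[2-(3-bromo-4-methoxyphenyl)ethyl]-3-methoxydibenzo[b,d]furan, via B-alkyl-9-BBN borane 20 (not isolated)
Conditions: 9-BBN, THF, rt → 50 °C; then 19 (1.1 equiv), PdCl2(dppf) (cat.), aq. K3PO4, DMF, rt → 40 °C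
Reagents that add atoms: none
Why: Anti-Markovnikov hydroboration of the styrene by 9-BBN, then B-alkyl Suzuki–Miyaura coupling; oxidative addition at C–I of 19 is much faster than at the hindered, electron-rich C–Br next to the methoxy group, so the bromide is kept for step 11.

Step 10
Reactants: 21 1-{2-[4-(benzyloxy)phenyl]ethyl}-7-[2-(3-bromo-4-methoxyphenyl)ethyl]-3-methoxydibenzo[b,d]furan
Product: 22 4-(2-{7-[2-(3-bromo-4-methoxyphenyl)ethyl]-3-methoxydibenzo[b,d]furan-1-yl}ethyl)phenol
Conditions: BCl3, pentamethylbenzene, CH2Cl2, −78 °C; then MeOH/H2O
Reagents that add atoms: none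
Why: Lewis acid debenzylation with pentamethylbenzene as a non-basic trap for the benzyl cation; at −78 °C the aryl methyl ethers and the aryl bromide (which hydrogenolysis would endanger) are left untouched.

Step 11
Reactants: 22 4-(2-{7-[2-(3-bromo-4-methoxyphenyl)ethyl]-3-methoxydibenzo[b,d]furan-1-yl}ethyl)phenol
Product: 23 asterelin A dimethyl ether (3-O,4'-O-dimethylasterelin A)
Conditions: CuI (20 mol%), N,N-dimethylglycine hydrochloride, Cs2CO3, 1,4-dioxane, high dilution (syringe pump), 100 °C
Reagents that add atoms: none
Why: Intramolecular Ullmann diaryl ether coupling with an amino acid ligand for copper; high dilution favours closure of the 18-membered ring over oligomerization, and only one phenol and one aryl bromide are present.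

Step 12
Reactants: 23 asterelin A dimethyl ether (3-O,4'-O-dimethylasterelin A)
Product: 24 asterelin A
Conditions: BBr3, CH2Cl2, −78 °C → rt; then H2O
Reagents that add atoms: none
Why: Lewis acid cleavage of both aryl methyl ethers by bromide attack at methyl in the boron-complexed ethers; the diaryl ether and furan C–O bonds lie on sp2 carbon and are not cleaved.

## Compound list

1 | 4-(benzyloxy)benzyl chloride | ClCc1ccc(OCc2ccccc2)cc1 | starting material
2 | trimethyl(prop-1-yn-1-yl)silane | CC#C[Si](C)(C)C | starting material
3 | {4-[4-(benzyloxy)phenyl]but-1-yn-1-yl}trimethylsilane | C[Si](C)(C)C#CCCc1ccc(OCc2ccccc2)cc1 | intermediate (not isolated)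
4 | 1-(benzyloxy)-4-(but-3-yn-1-yl)benzene | C#CCCc1ccc(OCc2ccccc2)cc1 | intermediate
5 | 5-chloro-2-iodophenol | Oc1cc(Cl)ccc1I | starting material
6 | trichloroethylene | ClC=C(Cl)Cl | starting material
7 | dichloroacetylene | ClC#CCl | intermediate (not isolated)
8 | 4-chloro-2-{[(E)-1,2-dichloroethenyl]oxy}-1-iodobenzene | Cl/C=C(/Cl)Oc1cc(Cl)ccc1I | intermediate
9 | 1-{4-[4-(benzyloxy)phenyl]but-1-yn-1-yl}-4-chloro-2-{[(E)-1,2-dichloroethenyl]oxy}benzene | Cl/C=C(/Cl)Oc1cc(Cl)ccc1C#CCCc1ccc(OCc2ccccc2)cc1 | intermediate
10 | 1-{4-[4-(benzyloxy)phenyl]but-1-yn-1-yl}-4-chloro-2-[(chloroethynyl)oxy]benzene | ClC#COc1cc(Cl)ccc1C#CCCc1ccc(OCc2ccccc2)cc1 | intermediate (not isolated)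
11 | [(2-{4-[4-(benzyloxy)phenyl]but-1-yn-1-yl}-5-chlorophenoxy)ethynyl]lithium | [Li]C#COc1cc(Cl)ccc1C#CCCc1ccc(OCc2ccccc2)cc1 | intermediate (not isolated)
12 | 1-{4-[4-(benzyloxy)phenyl]but-1-yn-1-yl}-4-chloro-2-(ethynyloxy)benzene | C#COc1cc(Cl)ccc1C#CCCc1ccc(OCc2ccccc2)cc1 | intermediate
13 | 2-ethynyl-4,4,5,5-tetramethyl-1,3,2-dioxaborolane | C#CB1OC(C)(C)C(C)(C)O1 | starting material
14 | 2-(1-{2-[4-(benzyloxy)phenyl]ethyl}-7-chlorodibenzo[b,d]furan-3-yl)-4,4,5,5-tetramethyl-1,3,2-dioxaborolane | Clc1ccc2c(c1)oc1cc(B3OC(C)(C)C(C)(C)O3)cc(CCc3ccc(OCc4ccccc4)cc3)c12 | intermediate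
15 | 1-{2-[4-(benzyloxy)phenyl]ethyl}-7-chlorodibenzo[b,d]furan-3-ol | Oc1cc(CCc2ccc(OCc3ccccc3)cc2)c2c(c1)oc1cc(Cl)ccc12 | intermediate
16 | 1-{2-[4-(benzyloxy)phenyl]ethyl}-7-chloro-3-methoxydibenzo[b,d]furan | COc1cc(CCc2ccc(OCc3ccccc3)cc2)c2c(c1)oc1cc(Cl)ccc12 | intermediate
17 | 2-ethenyl-4,4,5,5-tetramethyl-1,3,2-dioxaborolane | C=CB1OC(C)(C)C(C)(C)O1 | starting material
18 | 1-{2-[4-(benzyloxy)phenyl]ethyl}-7-ethenyl-3-methoxydibenzo[b,d]furan | COc1cc(CCc2ccc(OCc3ccccc3)cc2)c2c(c1)oc1cc(C=C)ccc12 | intermediate
19 | 2-bromo-4-iodo-1-methoxybenzene | COc1ccc(I)cc1Br | starting material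
20 | 9-[2-(1-{2-[4-(benzyloxy)phenyl]ethyl}-3-methoxydibenzo[b,d]furan-7-yl)ethyl]-9-borabicyclo[3.3.1]nonane | COc1cc(CCc2ccc(OCc3ccccc3)cc2)c2c(c1)oc1cc(CCB3C4CCCC3CCC4)ccc12 | intermediate (not isolated)
21 | 1-{2-[4-(benzyloxy)phenyl]ethyl}-7-[2-(3-bromo-4-methoxyphenyl)ethyl]-3-methoxydibenzo[b,d]furan | COc1cc(CCc2ccc(OCc3ccccc3)cc2)c2c(c1)oc1cc(CCc3ccc(OC)c(Br)c3)ccc12 | intermediate
22 | 4-(2-{7-[2-(3-bromo-4-methoxyphenyl)ethyl]-3-methoxydibenzo[b,d]furan-1-yl}ethyl)phenol | COc1cc(CCc2ccc(O)cc2)c2c(c1)oc1cc(CCc3ccc(OC)c(Br)c3)ccc12 | intermediate
23 | asterelin A dimethyl ether (3-O,4'-O-dimethylasterelin A) | COc1cc2c3c(c1)oc1cc(ccc13)CCc1ccc(OC)c(c1)Oc1ccc(cc1)CC2 | intermediate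
24 | asterelin A | Oc1cc2c3c(c1)oc1cc(ccc13)CCc1ccc(O)c(c1)Oc1ccc(cc1)CC2 | target

## Step count and least certain steps

Total step count: 12. Longest linear sequence: 11 steps (from 1 through steps 1 and 3 to 12, or from 5 through steps 2 to 12).

**Step 5 (key step).** The most likely failure is self-trimerization or oligomerization of 12 through its reactive terminal ynol ether, which could outrun the cross reaction. Protolytic loss of the alkynyl C–B bond of 13 before insertion is a second risk. A third is insertion of 13 in the reverse orientation, if the steric difference between the two metallacycle termini is not decisive.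
Fallback, from 12 back to 15: the same rhodium-catalysed cycloaddition of 12 would be run with but-3-yn-2-one, a robust electron-poor monoalkyne that pairs well with an electron-rich diyne. It should give the ketone 1-(1-{2-[4-(benzyloxy)phenyl]ethyl}-7-chlorodibenzo[b,d]furan-3-yl)ethan-1-one F1. Baeyer–Villiger oxidation (mCPBA, NaHCO3, CH2Cl2, aryl migration) would give 1-{2-[4-(benzyloxy)phenyl]ethyl}-7-chlorodibenzo[b,d]furan-3-yl acetate F2, and methanolysis (K2CO3, MeOH) would return to 15. Carbon, not boron, is then the masked hydroxyl.

**Step 4.** The most likely failure is hydration or polymerization of the terminal ynol ether during quench and chromatography, because the electron-rich triple bond adds water under traces of acid. Ortho-metalation next to the aryl chloride could also compete if the temperature drifts upward.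
Fallback, from 9 back to 12: the acetylide 11 would be generated as in step 4 and trapped with chlorotri(propan-2-yl)silane, giving the shielded, storable silyl ynol ether [(2-{4-[4-(benzyloxy)phenyl]but-1-yn-1-yl}-5-chlorophenoxy)ethynyl]tri(propan-2-yl)silane F3. Tetrabutylammonium fluoride (THF, 0 °C) immediately before step 5 would release 12.

**Step 9.** The most likely failure is oxidative addition at C–Br as well as C–I, leading to double alkylation, because excess borane meets a product that still carries a bromide. Protodeboronation or β-hydride loss from the alkylborane is a second risk, since it returns unfunctionalized material.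
Fallback, from 18 back to 21: Heck coupling of 18 with 19 under ligand-free conditions (Pd(OAc)2, Bu4NCl, NaHCO3, DMF, 60 °C), selective for C–I, would give the stilbene 1-{2-[4-(benzyloxy)phenyl]ethyl}-7-[(E)-2-(3-bromo-4-methoxyphenyl)ethenyl]-3-methoxydibenzo[b,d]furan F4. Diimide reduction (p-toluenesulfonyl hydrazide, NaOAc, THF/H2O, reflux) would saturate the alkene without touching C–Br or O–benzyl and give 21.

**Step 11.** The most likely failure is intermolecular etherification to dimers and oligomers, because the ring must close around a rigid tricycle. Reductive loss of bromine is a second risk, because copper adds slowly to the hindered, electron-rich ortho-methoxy bromide.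
Fallback, from 18 back to 24: this replaces the copper coupling by an activated nucleophilic aromatic substitution. The sequence is:
- 18 would be hydroborated as in step 9 to 20 and coupled with 4-bromo-2-fluorobenzaldehyde (PdCl2(dppf), aq. K3PO4) to 4-[2-(1-{2-[4-(benzyloxy)phenyl]ethyl}-3-methoxydibenzo[b,d]furan-7-yl)ethyl]-2-fluorobenzaldehyde F5.
- Debenzylation (BCl3, pentamethylbenzene, −78 °C) would give 2-fluoro-4-(2-{1-[2-(4-hydroxyphenyl)ethyl]-3-methoxydibenzo[b,d]furan-7-yl}ethyl)benzaldehyde F6.
- K2CO3 in DMF at high dilution and 100 °C would let the phenoxide displace the fluoride ortho to the formyl group, closing the macrocyclic aldehyde (23 with CHO in place of the 4'-methoxy group) F7.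
- mCPBA (Baeyer–Villiger/Dakin-type aryl migration, favoured by the ortho aryloxy group) would give the formate 3-O-methylasterelin A 4'-O-formate F8.
- K2CO3 in MeOH would give 3-O-methylasterelin A F9, and BBr3 would give 24.

## Further compounds

F1 | step 5 | 1-(1-{2-[4-(benzyloxy)phenyl]ethyl}-7-chlorodibenzo[b,d]furan-3-yl)ethan-1-one | CC(=O)c1cc(CCc2ccc(OCc3ccccc3)cc2)c2c(c1)oc1cc(Cl)ccc12
F2 | step 5 | 1-{2-[4-(benzyloxy)phenyl]ethyl}-7-chlorodibenzo[b,d]furan-3-yl acetate | CC(=O)Oc1cc(CCc2ccc(OCc3ccccc3)cc2)c2c(c1)oc1cc(Cl)ccc12
F3 | step 4 | [(2-{4-[4-(benzyloxy)phenyl]but-1-yn-1-yl}-5-chlorophenoxy)ethynyl]tri(propan-2-yl)silane | CC(C)[Si](C#COc1cc(Cl)ccc1C#CCCc1ccc(OCc2ccccc2)cc1)(C(C)C)C(C)C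
F4 | step 9 | 1-{2-[4-(benzyloxy)phenyl]ethyl}-7-[(E)-2-(3-bromo-4-methoxyphenyl)ethenyl]-3-methoxydibenzo[b,d]furan | COc1cc(CCc2ccc(OCc3ccccc3)cc2)c2c(c1)oc1cc(/C=C/c3ccc(OC)c(Br)c3)ccc12
F5 | step 11 | 4-[2-(1-{2-[4-(benzyloxy)phenyl]ethyl}-3-methoxydibenzo[b,d]furan-7-yl)ethyl]-2-fluorobenzaldehyde | COc1cc(CCc2ccc(OCc3ccccc3)cc2)c2c(c1)oc1cc(CCc3ccc(C=O)c(F)c3)ccc12
F6 | step 11 | 2-fluoro-4-(2-{1-[2-(4-hydroxyphenyl)ethyl]-3-methoxydibenzo[b,d]furan-7-yl}ethyl)benzaldehyde | COc1cc(CCc2ccc(O)cc2)c2c(c1)oc1cc(CCc3ccc(C=O)c(F)c3)ccc12
F7 | step 11 | macrocyclic aldehyde (23 with CHO in place of the 4'-methoxy group) | COc1cc2c3c(c1)oc1cc(ccc13)CCc1ccc(C=O)c(c1)Oc1ccc(cc1)CC2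
F8 | step 11 | 3-O-methylasterelin A 4'-O-formate | COc1cc2c3c(c1)oc1cc(ccc13)CCc1ccc(OC=O)c(c1)Oc1ccc(cc1)CC2
F9 | step 11 | 3-O-methylasterelin A | COc1cc2c3c(c1)oc1cc(ccc13)CCc1ccc(O)c(c1)Oc1ccc(cc1)CC2
A1 | alternative 1 | macrocyclic 2-arylphenol (O5–C5a seco form of 23 with free C4a hydroxyl) | COc1cc2c(c(O)c1)-c1ccc(cc1)CCc1ccc(OC)c(c1)Oc1ccc(cc1)CC2
A2 | alternative 1 | asterelin A dimethyl ether (same compound as 23) | COc1cc2c3c(c1)oc1cc(ccc13)CCc1ccc(OC)c(c1)Oc1ccc(cc1)CC2
A3 | alternative 2 | methyl (4-bromo-2-fluorophenyl)acetate | COC(=O)Cc1ccc(Br)cc1F
A4 | alternative 2 | (E)-6-[4-(benzyloxy)phenyl]hex-3-en-2-one | CC(=O)/C=C/CCc1ccc(OCc2ccccc2)cc1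
A5 | alternative 2 | trans-4-(4-bromo-2-fluorophenyl)-5-{2-[4-(benzyloxy)phenyl]ethyl}cyclohexane-1,3-dione (racemic, one enantiomer drawn) | O=C1CC(=O)[C@@H](c2ccc(Br)cc2F)[C@H](CCc2ccc(OCc3ccccc3)cc2)C1
A6 | alternative 2 | 1-{2-[4-(benzyloxy)phenyl]ethyl}-7-bromodibenzo[b,d]furan-3-ol | Oc1cc(CCc2ccc(OCc3ccccc3)cc2)c2c(c1)oc1cc(Br)ccc12
A7 | alternative 3 | 2-(benzyloxy)-1-iodo-4-methoxybenzene | COc1ccc(I)c(OCc2ccccc2)c1
A8 | alternative 3 | 1-(benzyloxy)-4-(2-bromoethyl)benzene | BrCCc1ccc(OCc2ccccc2)cc1
A9 | alternative 3 | (4-chloro-2-fluorophenyl)boronic acid | OB(O)c1ccc(Cl)cc1F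
A10 | alternative 3 | 2-(benzyloxy)-6-{2-[4-(benzyloxy)phenyl]ethyl}-4'-chloro-2'-fluoro-4-methoxybiphenyl | COc1cc(CCc2ccc(OCc3ccccc3)cc2)c(-c2ccc(Cl)cc2F)c(OCc2ccccc2)c1
A11 | alternative 3 | 4-[2-(7-chloro-3-methoxydibenzo[b,d]furan-1-yl)ethyl]phenol | COc1cc(CCc2ccc(O)cc2)c2c(c1)oc1cc(Cl)ccc12
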